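**Assumption:** Praesorether F has no stereocentre (it is achiral), so no enantiocontrol is needed; the only stereo-defined species in the route is the E-hydrazone intermediate 11.

## Retrosynthetic overview

1. No ring is built. Rings A and C both come from methyl orsellinate (one formylation gives methyl haematommate for both), and ring B comes from orcinol.
2. Last skeletal bond: the diaryl ether C–O, by SNAr of a ring-B phenol on a 2-fluoro-haematommate (ring C), then global debenzylation.
3. The ring-B phenol comes from C–H formylation and Dakin oxidation of a diarylmethane whose ring B is still symmetrical, so both open ring-B sites are equivalent.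
4. Key C–C bond (ArA–CH2–ArB): the formyl carbon of a haematommate, as its N–H hydrazone, acts as a benzyl-carbanion equivalent. Under Ni catalysis it is joined to C-2 of a 2-iodo-orcinol ether with loss of N2, so an aldehyde carbon and an aryl-halide carbon (both normally electrophilic) give the CH2 bridge directly.

## Route

Step 1
Reactants: 1 methyl orsellinate (methyl 2,4-dihydroxy-6-methylbenzoate)
Product: 3 methyl haematommate (methyl 3-formyl-2,4-dihydroxy-6-methylbenzoate), via chloro(methoxy)methyl arene 2 (not isolated)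
Conditions: Cl2CHOMe (1.1 equiv), TiCl4 (2.2 equiv), CH2Cl2, 0 °C to rt; then H2O
Reagents that add atoms: dichloromethyl methyl ether COC(Cl)Cl (formyl carbon); water O (formyl oxygen)
Why: Rieche formylation, in which the titanium phenoxide directs the electrophile to C-3, the position ortho to both hydroxyls; the minor 5-formyl isomer is removed by crystallisation or chromatography.

Step 2
Reactants: 3 methyl haematommate
Product: 4 methyl 2,4-bis(benzyloxy)-3-formyl-6-methylbenzoate
Conditions: BnBr (2.5 equiv), K2CO3 (3 equiv), DMF, 60 °C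
Reagents that add atoms: benzyl bromide BrCc1ccccc1
Why: Williamson etherification under forcing conditions alkylates both chelated phenols and leaves no acidic O–H for the nickel step.

Step 3
Reactants: 3 methyl haematommate
Product: 5 methyl 4-(benzyloxy)-3-formyl-2-hydroxy-6-methylbenzoate
Conditions: BnBr (1.05 equiv), K2CO3 (1.1 equiv), acetone, 50 °C
Reagents that add atoms: benzyl bromide BrCc1ccccc1
Why: Williamson etherification with one equivalent goes to the less hindered 4-OH, because the 2-OH sits between the ester and the aldehyde and is the more strongly chelated one.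

Step 4
Reactants: 5 methyl 4-(benzyloxy)-3-formyl-2-hydroxy-6-methylbenzoate
Product: 7 methyl 4-(benzyloxy)-2-fluoro-3-formyl-6-methylbenzoate, via aryl fluorosulfonate 6 (not isolated)
Conditions: SO2F2 (balloon), anhydrous NMe4F (3 equiv), DMF, rt
Reagents that add atoms: sulfuryl fluoride O=S(=O)(F)F (the OSO2F group of 6 only); tetramethylammonium fluoride C[N+](C)(C)C.[F-] (the ring fluorine of 7)
Why: Deoxyfluorination of a phenol through its aryl fluorosulfonate, where fluoride displaces fluorosulfate by SNAr at a carbon activated by the ortho-formyl and ortho-ester groups.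

Step 5
Reactants: 8 orcinol (5-methylbenzene-1,3-diol)
Product: 9 2-iodo-5-methylbenzene-1,3-diol
Conditions: I2 (1.05 equiv), NaHCO3, H2O/THF, 0 °C to rt
Reagents that add atoms: iodine II
Why: Electrophilic aromatic iodination of a resorcinol under bicarbonate conditions goes selectively to C-2, between the two hydroxyls.

Step 6
Reactants: 9 2-iodo-5-methylbenzene-1,3-diol
Product: 10 1,3-bis(benzyloxy)-2-iodo-5-methylbenzene
Conditions: BnBr (2.3 equiv), K2CO3 (3 equiv), DMF, rt
Reagents that add atoms: benzyl bromide BrCc1ccccc1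
Why: Williamson etherification of both phenols gives a base-stable aryl iodide whose ring remains symmetrical.

Step 7 (key step)
Reactants: 4 methyl 2,4-bis(benzyloxy)-3-formyl-6-methylbenzoate; 10 1,3-bis(benzyloxy)-2-iodo-5-methylbenzene
Product: 12 methyl 2,4-bis(benzyloxy)-3-[[2,6-bis(benzyloxy)-4-methylphenyl]methyl]-6-methylbenzoate, via hydrazone 11 (not isolated)
Conditions: N2H4·H2O (1.2 equiv), THF, 4 Å MS, rt; then 10, Ni(cod)2 (10 mol %), PMe3 (20 mol %), K3PO4 (2 equiv), THF, 70 °C
Reagents that add atoms: hydrazine hydrate NN.O (its nitrogens are in 11 only and leave as N2; 12 keeps only hydrogen from it)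
Why: Proposed new method: the N–H hydrazone 11 serves as a benzyl-carbanion equivalent of aldehyde 4 (carbonyl umpolung), so that oxidative addition of 10 to Ni(0), N-coordination and deprotonation of 11, and a six-membered N2-extruding C–C bond formation (a metal-templated Wolff–Kishner-type step) give the CH2-bridged product directly; the closest known reaction type is the nickel-catalysed cross-coupling of aldehyde hydrazones with aryl halides, here stretched to partners that are 2,6-dioxygenated on both sides.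

Step 8
Reactants: 12 methyl 2,4-bis(benzyloxy)-3-[[2,6-bis(benzyloxy)-4-methylphenyl]methyl]-6-methylbenzoate
Product: 14 methyl 2,4-bis(benzyloxy)-3-[[2,6-bis(benzyloxy)-3-formyl-4-methylphenyl]methyl]-6-methylbenzoate, via iminium chloride 13 (not isolated)
Conditions: POCl3 (1.5 equiv), DMF, 0 to 60 °C; then H2O
Reagents that add atoms: N,N-dimethylformamide CN(C)C=O (formyl carbon); water O (formyl oxygen)
Why: Vilsmeier–Haack formylation attacks the ester-free ring B, the more electron-rich ring, at either of its two equivalent C–H positions (ortho to one OBn, para to the other), so a single mono-aldehyde results.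

Step 9
Reactants: 14 methyl 2,4-bis(benzyloxy)-3-[[2,6-bis(benzyloxy)-3-formyl-4-methylphenyl]methyl]-6-methylbenzoate
Product: 16 methyl 2,4-bis(benzyloxy)-3-[[2,6-bis(benzyloxy)-3-hydroxy-4-methylphenyl]methyl]-6-methylbenzoate, via aryl formate 15 (not isolated)
Conditions: mCPBA (1.3 equiv), CH2Cl2, 0 °C to rt; then K2CO3 (0.2 equiv), MeOH, rt
Reagents that add atoms: meta-chloroperoxybenzoic acid OOC(=O)c1cccc(Cl)c1 (the inserted oxygen)
Why: Dakin-type Baeyer–Villiger oxidation, in which the ortho,para-dialkoxyaryl group migrates in preference to H to give the formate, which mild methanolysis cleaves to the phenol.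

Step 10
Reactants: 16 methyl 2,4-bis(benzyloxy)-3-[[2,6-bis(benzyloxy)-3-hydroxy-4-methylphenyl]methyl]-6-methylbenzoate; 7 methyl 4-(benzyloxy)-2-fluoro-3-formyl-6-methylbenzoate
Product: 17 penta-O-benzyl praesorether F (methyl 2,4-bis(benzyloxy)-3-[[2,6-bis(benzyloxy)-3-[3-(benzyloxy)-2-formyl-6-(methoxycarbonyl)-5-methylphenoxy]-4-methylphenyl]methyl]-6-methylbenzoate)
Conditions: K2CO3 (1.5 equiv), DMF, Ar, 60 °C
Reagents that add atoms: none
Why: SNAr of the only free phenoxide on a fluoride flanked by formyl and ester groups, a type of substitution that tolerates the ortho substituents on both partners.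

Step 11
Reactants: 17 penta-O-benzyl praesorether F
Product: 18 praesorether F
Conditions: H2 (1 atm), 10 % Pd/C, EtOAc, rt, stopped at full conversion
Reagents that add atoms: none
Why: Catalytic hydrogenolysis removes all five benzyl ethers while the methyl esters, the diaryl ether, the diarylmethane and (in EtOAc at 1 atm) the chelated aryl aldehyde are left intact.

## Compound list

1 | methyl orsellinate (methyl 2,4-dihydroxy-6-methylbenzoate) | COC(=O)c1c(C)cc(O)cc1O | starting material
2 | methyl 3-[chloro(methoxy)methyl]-2,4-dihydroxy-6-methylbenzoate (racemic; present as its titanium phenoxide) | COC(=O)c1c(C)cc(O)c(C(Cl)OC)c1O | intermediate (not isolated)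
3 | methyl haematommate (methyl 3-formyl-2,4-dihydroxy-6-methylbenzoate) | COC(=O)c1c(C)cc(O)c(C=O)c1O | intermediate
4 | methyl 2,4-bis(benzyloxy)-3-formyl-6-methylbenzoate | COC(=O)c1c(C)cc(OCc2ccccc2)c(C=O)c1OCc3ccccc3 | intermediate
5 | methyl 4-(benzyloxy)-3-formyl-2-hydroxy-6-methylbenzoate | COC(=O)c1c(C)cc(OCc2ccccc2)c(C=O)c1O | intermediate
6 | methyl 4-(benzyloxy)-2-[(fluorosulfonyl)oxy]-3-formyl-6-methylbenzoate | COC(=O)c1c(C)cc(OCc2ccccc2)c(C=O)c1OS(=O)(=O)F | intermediate (not isolated)
7 | methyl 4-(benzyloxy)-2-fluoro-3-formyl-6-methylbenzoate | COC(=O)c1c(C)cc(OCc2ccccc2)c(C=O)c1F | intermediate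
8 | orcinol (5-methylbenzene-1,3-diol) | Cc1cc(O)cc(O)c1 | starting material
9 | 2-iodo-5-methylbenzene-1,3-diol | Cc1cc(O)c(I)c(O)c1 | intermediate
10 | 1,3-bis(benzyloxy)-2-iodo-5-methylbenzene | Cc1cc(OCc2ccccc2)c(I)c(OCc3ccccc3)c1 | intermediate
11 | methyl 2,4-bis(benzyloxy)-3-[(E)-hydrazinylidenemethyl]-6-methylbenzoate | COC(=O)c1c(C)cc(OCc2ccccc2)c(/C=N/N)c1OCc3ccccc3 | intermediate (not isolated)
12 | methyl 2,4-bis(benzyloxy)-3-[[2,6-bis(benzyloxy)-4-methylphenyl]methyl]-6-methylbenzoate | COC(=O)c1c(C)cc(OCc2ccccc2)c(Cc3c(OCc4ccccc4)cc(C)cc3OCc5ccccc5)c1OCc6ccccc6 | intermediate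
13 | N,N-dimethyliminium chloride of aldehyde 14 (ring-B–CH=NMe2+ Cl−) | COC(=O)c1c(C)cc(OCc2ccccc2)c(Cc3c(OCc4ccccc4)cc(C)c(C=[N+](C)C)c3OCc5ccccc5)c1OCc6ccccc6.[Cl-] | intermediate (not isolated)
14 | methyl 2,4-bis(benzyloxy)-3-[[2,6-bis(benzyloxy)-3-formyl-4-methylphenyl]methyl]-6-methylbenzoate | COC(=O)c1c(C)cc(OCc2ccccc2)c(Cc3c(OCc4ccccc4)cc(C)c(C=O)c3OCc5ccccc5)c1OCc6ccccc6 | intermediate
15 | methyl 2,4-bis(benzyloxy)-3-[[2,6-bis(benzyloxy)-3-(formyloxy)-4-methylphenyl]methyl]-6-methylbenzoate | COC(=O)c1c(C)cc(OCc2ccccc2)c(Cc3c(OCc4ccccc4)cc(C)c(OC=O)c3OCc5ccccc5)c1OCc6ccccc6 | intermediate (not isolated)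
16 | methyl 2,4-bis(benzyloxy)-3-[[2,6-bis(benzyloxy)-3-hydroxy-4-methylphenyl]methyl]-6-methylbenzoate | COC(=O)c1c(C)cc(OCc2ccccc2)c(Cc3c(OCc4ccccc4)cc(C)c(O)c3OCc5ccccc5)c1OCc6ccccc6 | intermediate
17 | penta-O-benzyl praesorether F | COC(=O)c1c(C)cc(OCc2ccccc2)c(Cc3c(OCc4ccccc4)cc(C)c(Oc7c(C=O)c(OCc8ccccc8)cc(C)c7C(=O)OC)c3OCc5ccccc5)c1OCc6ccccc6 | intermediate
18 | praesorether F | COC(=O)c1c(C)cc(O)c(Cc2c(O)cc(C)c(Oc3c(C=O)c(O)cc(C)c3C(=O)OC)c2O)c1O | target

## Step count and risks

Total step count: 11. Longest linear sequence: 7 steps (steps 1, 2, 7, 8, 9, 10, 11 from methyl orsellinate; equally steps 5, 6, 7, 8, 9, 10, 11 from orcinol).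

**Step 7 (most likely to fail).** Both coupling partners are 2,6-dioxygenated, so the nickel step may stall or give only Wolff–Kishner reduction of 11. The fallback sets out from 4 (with 10 unchanged) and comes back at 12. It keeps the benzylic carbon nucleophilic but uses a zinc reagent: reduce 4 with NaBH4 in MeOH at 0 °C to the benzylic alcohol methyl 2,4-bis(benzyloxy)-3-(hydroxymethyl)-6-methylbenzoate F1. Convert it with SOCl2 in CH2Cl2 at 0 °C into the benzylic chloride methyl 2,4-bis(benzyloxy)-3-(chloromethyl)-6-methylbenzoate F2. Insert zinc (Zn dust, LiCl, THF, rt) to give the benzylzinc reagent {[2,6-bis(benzyloxy)-3-(methoxycarbonyl)-4-methylphenyl]methyl}zinc chloride F3. A Negishi coupling of F3 with 10 (Pd(OAc)2, SPhos, THF, 50 °C) then gives 12.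

**Step 4.** The chelated, doubly ortho-substituted phenol may resist fluorosulfonylation, or the aldehyde may suffer under anhydrous fluoride. The fallback sets out from 5 and comes back at 17, replacing steps 4 and 10. Treat 5 with Tf2O and pyridine in CH2Cl2 at 0 °C to give the aryl triflate methyl 4-(benzyloxy)-3-formyl-6-methyl-2-[(trifluoromethylsulfonyl)oxy]benzoate F4. Join F4 to phenol 16 by palladium-catalysed C–O cross-coupling (tBuBrettPhos-Pd precatalyst, K3PO4, toluene, 100 °C) in place of the fluoride SNAr.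

**Step 8.** Ring A may compete in the formylation, or the crowded ring-B position may react sluggishly. The fallback sets out from 12 and comes back at 16, bypassing 13 to 15. Brominate 12 with NBS (1.0 equiv, MeCN, 0 °C) to the aryl bromide methyl 2,4-bis(benzyloxy)-3-[[2,6-bis(benzyloxy)-3-bromo-4-methylphenyl]methyl]-6-methylbenzoate F5. Convert it by Miyaura borylation (B2pin2, Pd/XPhos, KOAc, dioxane, 90 °C) into the pinacol boronate methyl 2,4-bis(benzyloxy)-3-[[2,6-bis(benzyloxy)-4-methyl-3-(4,4,5,5-tetramethyl-1,3,2-dioxaborolan-2-yl)phenyl]methyl]-6-methylbenzoate F6. Oxidise F6 with NaBO3·4H2O in THF/H2O at rt to the phenol 16.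

## Further compounds

F1 | step 7 | methyl 2,4-bis(benzyloxy)-3-(hydroxymethyl)-6-methylbenzoate | COC(=O)c1c(C)cc(OCc2ccccc2)c(CO)c1OCc3ccccc3
F2 | step 7 | methyl 2,4-bis(benzyloxy)-3-(chloromethyl)-6-methylbenzoate | COC(=O)c1c(C)cc(OCc2ccccc2)c(CCl)c1OCc3ccccc3
F3 | step 7 | {[2,6-bis(benzyloxy)-3-(methoxycarbonyl)-4-methylphenyl]methyl}zinc chloride | COC(=O)c1c(C)cc(OCc2ccccc2)c(C[Zn]Cl)c1OCc3ccccc3
F4 | step 4 | methyl 4-(benzyloxy)-3-formyl-6-methyl-2-[(trifluoromethylsulfonyl)oxy]benzoate | COC(=O)c1c(C)cc(OCc2ccccc2)c(C=O)c1OS(=O)(=O)C(F)(F)F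
F5 | step 8 | methyl 2,4-bis(benzyloxy)-3-[[2,6-bis(benzyloxy)-3-bromo-4-methylphenyl]methyl]-6-methylbenzoate | COC(=O)c1c(C)cc(OCc2ccccc2)c(Cc3c(OCc4ccccc4)cc(C)c(Br)c3OCc5ccccc5)c1OCc6ccccc6
F6 | step 8 | methyl 2,4-bis(benzyloxy)-3-[[2,6-bis(benzyloxy)-4-methyl-3-(4,4,5,5-tetramethyl-1,3,2-dioxaborolan-2-yl)phenyl]methyl]-6-methylbenzoate | COC(=O)c1c(C)cc(OCc2ccccc2)c(Cc3c(OCc4ccccc4)cc(C)c(B7OC(C)(C)C(C)(C)O7)c3OCc5ccccc5)c1OCc6ccccc6
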